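**Assumptions.** The target has no stereocenters, so there is no enantiomer to control. The 3-O-sulfate monoester is isolated as a salt (K⁺ or Et₃NH⁺), because the free acid of an enol-type sulfate is labile. Its formula is the SMILES given.

## Retrosynthetic overview
1. Kaempferol 3-O-sulfate comes from the 3-O-sulfate of 5,7,4'-tri-O-benzylkaempferol by hydrogenolysis. Sulfate monoester salts survive H₂/Pd.
2. The sulfate is placed on the free 3-OH of tribenzylkaempferol. Protecting 5, 7 and 4' as benzyl ethers gives regiocontrol that direct sulfation of kaempferol cannot, since 7-OH and 4'-OH are more acidic than 3-OH.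
3. The tribenzyl flavonol comes from the chalcone by Algar–Flynn–Oyamada (AFO) oxidative cyclisation. This forms the pyranone ring (C ring) and installs 3-OH in one step.
4. The chalcone comes from Claisen–Schmidt condensation of 4,6-bis(benzyloxy)-2-hydroxyacetophenone with 4-benzyloxybenzaldehyde. The acetophenone comes from regioselective dibenzylation of phloroacetophenone. The A ring is therefore present from the start, the B ring arrives with the aldehyde, and the C ring closes in step 3.

## Forward route

**Step 1**
Reactants: 1 (2,4,6-trihydroxyacetophenone), 2 (benzyl bromide)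
Product: 3 (1-[4,6-bis(benzyloxy)-2-hydroxyphenyl]ethan-1-one)
Conditions: 2 (2.1 equiv), K₂CO₃, acetone, reflux
Reagents that add atoms: benzyl bromide, BrCc1ccccc1
Why: Williamson etherification. The 2-OH is locked in a hydrogen bond to the acetyl C=O and is much less acidic and nucleophilic, so only the 4-OH and 6-OH are benzylated. No stereocenter is formed.

**Step 2**
Reactants: 3, 4 (4-(benzyloxy)benzaldehyde)
Product: 5 ((E)-1-[4,6-bis(benzyloxy)-2-hydroxyphenyl]-3-[4-(benzyloxy)phenyl]prop-2-en-1-one)
Conditions: 50% aq. KOH, EtOH, rt, 24 h
Reagents that add atoms: none (the aldehyde is a numbered reactant and water is lost)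
Why: Claisen–Schmidt (aldol) condensation. Dehydration gives the thermodynamically favoured E-enone, and the only new stereochemical element is this alkene geometry.

**Step 3**
Reactants: 5, 6 (hydrogen peroxide)
Product: 7 (5,7,4'-tri-O-benzylkaempferol, i.e. 5,7-bis(benzyloxy)-2-[4-(benzyloxy)phenyl]-3-hydroxy-4H-chromen-4-one)
Conditions: 6 (30% aq.), NaOH, MeOH/THF, 0 °C to rt
Reagents that add atoms: hydrogen peroxide, OO (supplies the 3-OH oxygen)
Why: Algar–Flynn–Oyamada reaction. Nucleophilic epoxidation of the enone is followed by phenoxide opening of the epoxide (6-endo) to give a 3-hydroxyflavanone, which is oxidised to the flavonol. The transient stereocenters at C2 and C3 are destroyed on aromatisation, so the product is achiral.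

**Step 4**
Reactants: 7, 8 (sulfur trioxide–triethylamine complex)
Product: 9 (triethylammonium 5,7,4'-tri-O-benzylkaempferol 3-O-sulfate)
Conditions: 8 (3–5 equiv), MeCN, 60 °C
Reagents that add atoms: SO₃·NEt₃, O=S(=O)=O.CCN(CC)CC
Why: O-sulfation of the only free hydroxyl by an amine–SO₃ complex. The 5-, 7- and 4'-oxygens are benzylated, so 3-O is the only site available.

**Step 5**
Reactants: 9, 10 (hydrogen)
Product: 11 (kaempferol 3-O-sulfate, isolated as its K⁺ or Et₃NH⁺ salt)
Conditions: H₂ (1 atm), 10% Pd/C, MeOH/THF, rt; then K⁺ ion exchange if the potassium salt is wanted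
Reagents that add atoms: hydrogen, [H][H]
Why: Pd-catalysed hydrogenolysis cleaves the three benzyl ethers (toluene is lost) and leaves the aryl sulfate monoester and the C2=C3 bond intact. This gives the achiral target.

## Self-check
- **Structure:** 11 has the chromen-4-one core (6-membered pyranone fused to the benzo ring), 2-(4-hydroxyphenyl), 3-OSO₃H, and 5-OH and 7-OH. This matches O=c1c(OS(=O)(=O)O)c(-c2ccc(O)cc2)oc2cc(O)cc(O)c12.
- **Atom mapping:** the acetophenone 6'-OBn becomes 5-OBn and the 4'-OBn becomes 7-OBn. The chalcone 2'-O becomes the ring oxygen O1, and the aldehyde carbon becomes C2 with the 4-OBn-phenyl B ring.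
- **Protecting groups:** benzyl ethers survive K₂CO₃, KOH and H₂O₂/NaOH. The sulfate (a salt) survives H₂/Pd. The free 3-OH is the only nucleophile in step 4.
- **Stereocenters:** the target has none, and none are carried or scrambled.

## Compound list
1 | 2,4,6-trihydroxyacetophenone | CC(=O)c1c(O)cc(O)cc1O | starting material
2 | benzyl bromide | BrCc1ccccc1 | starting material (reagent)
3 | 4,6-bis(benzyloxy)-2-hydroxyacetophenone | CC(=O)c1c(OCc2ccccc2)cc(OCc2ccccc2)cc1O | intermediate
4 | 4-(benzyloxy)benzaldehyde | O=Cc1ccc(OCc2ccccc2)cc1 | starting material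
5 | (E)-2'-hydroxy-4,4',6'-tris(benzyloxy)chalcone | O=C(/C=C/c1ccc(OCc2ccccc2)cc1)c1c(O)cc(OCc2ccccc2)cc1OCc1ccccc1 | intermediate
6 | hydrogen peroxide | OO | starting material (reagent)
7 | 5,7,4'-tri-O-benzylkaempferol | O=c1c(O)c(-c2ccc(OCc3ccccc3)cc2)oc2cc(OCc3ccccc3)cc(OCc3ccccc3)c12 | intermediate
8 | sulfur trioxide–triethylamine complex | O=S(=O)=O.CCN(CC)CC | starting material (reagent)
9 | triethylammonium 5,7,4'-tri-O-benzylkaempferol 3-O-sulfate | CC[NH+](CC)CC.O=c1c(OS(=O)(=O)[O-])c(-c2ccc(OCc3ccccc3)cc2)oc2cc(OCc3ccccc3)cc(OCc3ccccc3)c12 | intermediate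
10 | hydrogen | [H][H] | starting material (reagent)
11 | kaempferol 3-O-sulfate | O=c1c(OS(=O)(=O)O)c(-c2ccc(O)cc2)oc2cc(O)cc(O)c12 | target

## Totals
Total steps: 5. Longest linear sequence: 5 (1 → 3 → 5 → 7 → 9 → 11).

## Three steps most likely to fail
1. **Step 3 (AFO).** Aurone formation and over-oxidation can compete, and yields are often modest. Fallback: Auwers route. Make the aurone from the chalcone, brominate it to the dibromide, and treat with KOH/EtOH to give the tribenzyl flavonol 7.
2. **Step 4 (sulfation).** The 3-OH is weakly nucleophilic and sits next to the C4 carbonyl, so conversion may be low. Fallback: change the sulfate-installing reagent to trichloroethyl chlorosulfate (Cl₃CCH₂OSO₂Cl) with base, then hydrogenolyse the benzyl ethers and remove the trichloroethyl group with Zn/NH₄OAc.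
3. **Step 5 (hydrogenolysis).** Over-reduction of C2=C3, incomplete debenzylation of the hindered 5-OBn, or sulfate loss are all possible. Fallback: switch the protecting group to allyl from step 1 onward (allyl bromide in place of BnBr). Remove the allyl groups at the end with Pd(PPh₃)₄ and a nucleophilic scavenger under neutral conditions, which avoids hydrogenation.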